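## Retrosynthetic overview

- The strategy rests on C3 of the pentanoic acid chain (Cβ). It is the central carbon of a latent 1,5-dialdehyde, OHC–CH2–Cβ–Cγ–CHO, which is the ring-opened form of a 2-ethoxy-3,4-dihydro-2H-pyran (O1, C2–C6) with Cβ as C4 and Cγ as the enol-ether carbon C5.
- Last disconnection: the 5,5-dimethylfuran-2(5H)-ylidene ring is the cyclic enol ether formed between a tertiary alcohol and the ketone of a Cγ acyl group. Aqueous acid on pyran acid 23 opens the pyran and closes this ring.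
- The C5 acyl chain comes from formylation of the enol ether, acetylide addition, oxidation and semi-hydrogenation; CO2H is carried as CH2OTBDPS until the aldehydes are masked.
- Key disconnection: inverse-electron-demand oxa-Diels–Alder reaction of E-enal 10 with ethyl vinyl ether 11 forms C4–C3 and O1–C2 and sets Cβ. Enal 10 comes from cross-metathesis of diene 8 with crotonaldehyde; Cα is set by copper-catalysed enantioselective SN2′ alkenylation of phosphate 6.
- Ring order: the temporary dihydropyran (step 7) first, then the dihydrofuran (step 15), with loss of the pyran.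

Key step: step 7

Remark on geometry: the E configuration of the exocyclic enol ether double bond (Cβ branch beside the ring oxygen, formyl beside the ring CH) is assumed to be the thermodynamic one, so that acid equilibration in step 15 delivers it.

Remark on catalysts: L1 is a chiral 4,5-diphenylimidazolin-2-ylidene carrying an N-(2-sulfonatoaryl) group, used as its silver complex Ag2(L1)2. L2 is the dianion of the Schiff base from 3-(1-adamantyl)-2-hydroxy-5-methylbenzaldehyde and cis-1-aminoindan-2-ol. For both, the antipode is fixed by the outcome stated in the step, because which antipode delivers that outcome has not been assigned here and is to be taken from the known sense of induction of each catalyst.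

## Route

Step 1
Reactants: 1 hex-5-ynoic acid
Product: 2 hept-6-yn-2-one
Conditions: MeLi (3.3 equiv), Et2O, 0 °C → rt; inverse quench into ice-cold 1 M HCl
Reagents that add atoms: methyllithium, [Li]C
Why: Addition of MeLi to the lithium carboxylate (classical ketone synthesis from a carboxylic acid) gives a geminal dilithium alkoxide that cannot collapse before the aqueous quench, so addition stops at the methyl ketone; one further equivalent is spent on the alkyne C–H.

Step 2
Reactants: 2 hept-6-yn-2-one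
Product: 3 2-methyl-2-(pent-4-yn-1-yl)-1,3-dioxolane
Conditions: HOCH2CH2OH (3 equiv), p-TsOH·H2O (2 mol%), benzene, reflux, Dean–Stark
Reagents that add atoms: ethane-1,2-diol, OCCO
Why: Acid-catalysed ketalisation with azeotropic removal of water masks the ketone against the hydride and organolithium reagents of steps 5 and 10; the terminal alkyne is inert.

Step 3
Reactants: 4 (Z)-but-2-ene-1,4-diol
Product: 5 (Z)-4-{[tert-butyl(diphenyl)silyl]oxy}but-2-en-1-ol
Conditions: NaH (1.0 equiv), THF, 0 °C → rt; TBDPSCl (1.0 equiv)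
Reagents that add atoms: tert-butyl(chloro)diphenylsilane, CC(C)(C)[Si](Cl)(c1ccccc1)c1ccccc1
Why: Monosilylation of a symmetrical diol through its monosodium alkoxide (O-silylation); TBDPS is chosen because, unlike smaller silyl ethers, it should withstand the chloroiminium reagent of step 8.

Step 4
Reactants: 5 (Z)-4-{[tert-butyl(diphenyl)silyl]oxy}but-2-en-1-ol
Product: 6 (Z)-4-{[tert-butyl(diphenyl)silyl]oxy}but-2-en-1-yl diethyl phosphate
Conditions: ClP(O)(OEt)2 (1.2 equiv), Et3N, DMAP (cat.), CH2Cl2, 0 °C → rt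
Reagents that add atoms: diethyl chlorophosphate, CCOP(=O)(Cl)OCC
Why: O-Phosphorylation of the primary allylic alcohol installs the leaving group needed for copper-catalysed allylic substitution; no stereocentre is formed.

Step 5
Reactants: 3 2-methyl-2-(pent-4-yn-1-yl)-1,3-dioxolane; 6 (Z)-4-{[tert-butyl(diphenyl)silyl]oxy}but-2-en-1-yl diethyl phosphate
Product: 8 tert-butyl{[(2R)-2-ethenyl-3-methylidene-6-(2-methyl-1,3-dioxolan-2-yl)hexyl]oxy}diphenylsilane, via alkenylaluminium 7 (not isolated)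
Conditions: 3 (1.5 equiv), iBu2AlH (1.3 equiv per alkyne), Ni(dppp)Cl2 (3 mol%), THF, 0 → 22 °C; then 6, CuCl2·2H2O (5 mol%), Ag2(L1)2 (2.5 mol%), THF, −15 °C
Reagents that add atoms: none
Why: Nickel-catalysed hydroalumination with the bidentate dppp ligand places aluminium on the internal alkyne carbon, and the 2-alkenylaluminium 7 then transfers its alkenyl group in a copper-catalysed enantioselective SN2′ allylic substitution at the γ-carbon of 6, where the chiral sulfonate-bridged carbene ligand (antipode chosen for this outcome) differentiates the faces of the Z-alkene and sets Cα as R.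

Step 6
Reactants: 8 tert-butyl{[(2R)-2-ethenyl-3-methylidene-6-(2-methyl-1,3-dioxolan-2-yl)hexyl]oxy}diphenylsilane; 9 (E)-but-2-enal (crotonaldehyde)
Product: 10 (2E,4R)-4-({[tert-butyl(diphenyl)silyl]oxy}methyl)-5-methylidene-8-(2-methyl-1,3-dioxolan-2-yl)oct-2-enal
Conditions: second-generation Hoveyda–Grubbs catalyst RuCl2(H2IMes)(=CH-C6H4-2-OiPr) (5 mol%), 9 (5 equiv), CH2Cl2, 40 °C
Reagents that add atoms: none
Why: Olefin cross-metathesis engages only the monosubstituted vinyl group (the 1,1-disubstituted alkene is too hindered and the skipped diene cannot ring-close), and the conjugated product forms as the E-enal with loss of propene; Cα is untouched.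

Step 7
Reactants: 10 (2E,4R)-4-({[tert-butyl(diphenyl)silyl]oxy}methyl)-5-methylidene-8-(2-methyl-1,3-dioxolan-2-yl)oct-2-enal; 11 ethyl vinyl ether
Product: 12 tert-butyl{[(2R)-2-[(2R,4S)-2-ethoxy-3,4-dihydro-2H-pyran-4-yl]-3-methylidene-6-(2-methyl-1,3-dioxolan-2-yl)hexyl]oxy}diphenylsilane
Conditions: Cr(L2)Cl (10 mol%), 4 Å MS, 11 (10 equiv, neat), rt, 48–72 h
Reagents that add atoms: none
Why: The trivalent chromium centre of Cr(L2)Cl binds the aldehyde oxygen of 10 and lowers the LUMO of the 1-oxadiene O=C1–C2=C3, and ethyl vinyl ether adds in a concerted but asynchronous inverse-electron-demand [4+2] cycloaddition in which the C3–CH2 bond runs ahead of the O–CH(OEt) bond. The closest known reaction type is the chromium Schiff-base-catalysed hetero-Diels–Alder reaction of β-substituted α,β-unsaturated aldehydes with ethyl vinyl ether. The one ring formed, the dihydropyran, is closed by this intermolecular cycloaddition itself, with the regiochemistry fixed by polarity (nucleophilic CH2 of the enol ether to electrophilic C3, carbonyl oxygen to the alkoxy carbon). C4 (Cβ) is set by the catalyst, whose antipode is chosen so that the dienophile adds to the Si face of C3 and which is expected to override the modest bias of the adjacent Cα centre; C2 is set by the endo orientation of the ethoxy group, giving the 2,4-cis adduct, and is erased in step 15. The step needs chemoselectivity for the enal over the isolated 1,1-disubstituted alkene, which is neither a heterodiene nor an electron-rich dienophile, and it needs Cα to stay intact, which the CH2OSi substituent (no carbonyl at Cα) and the non-basic, sieve-dried medium should secure.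

Step 8
Reactants: 12 tert-butyl{[(2R)-2-[(2R,4S)-2-ethoxy-3,4-dihydro-2H-pyran-4-yl]-3-methylidene-6-(2-methyl-1,3-dioxolan-2-yl)hexyl]oxy}diphenylsilane
Product: 14 (2R,4S)-4-[(2R)-1-{[tert-butyl(diphenyl)silyl]oxy}-3-methylidene-6-(2-methyl-1,3-dioxolan-2-yl)hexan-2-yl]-2-ethoxy-3,4-dihydro-2H-pyran-5-carbaldehyde, via iminium chloride 13 (not isolated)
Conditions: POCl3 (1.3 equiv)/DMF (6 equiv) preformed at 0 °C, CH2Cl2, 0 °C → rt; then cold aq. NaOAc
Reagents that add atoms: N,N-dimethylformamide, CN(C)C=O; water, O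
Why: Vilsmeier–Haack formylation: the enol ether attacks the chloroiminium ion through its nucleophilic β-carbon C5, loss of the C5 proton restores the C5=C6 bond, and buffered aqueous work-up hydrolyses iminium salt 13 to the β-alkoxy enal; excess DMF takes up the HCl so that acetal, ketal and TBDPS ether should survive.

Step 9
Reactants: 15 2-methylbut-3-yn-2-ol
Product: 16 triethyl[(2-methylbut-3-yn-2-yl)oxy]silane
Conditions: TESCl (1.2 equiv), imidazole (2 equiv), DMAP (cat.), DMF, rt
Reagents that add atoms: chlorotriethylsilane, CC[Si](Cl)(CC)CC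
Why: Imidazole-promoted O-silylation of the tertiary propargylic alcohol keeps the hydroxyl from quenching the acetylide and from cyclising onto the later ynone.

Step 10
Reactants: 16 triethyl[(2-methylbut-3-yn-2-yl)oxy]silane; 14 (2R,4S)-4-[(2R)-1-{[tert-butyl(diphenyl)silyl]oxy}-3-methylidene-6-(2-methyl-1,3-dioxolan-2-yl)hexan-2-yl]-2-ethoxy-3,4-dihydro-2H-pyran-5-carbaldehyde
Product: 18 1-[(2R,4S)-4-[(2R)-1-{[tert-butyl(diphenyl)silyl]oxy}-3-methylidene-6-(2-methyl-1,3-dioxolan-2-yl)hexan-2-yl]-2-ethoxy-3,4-dihydro-2H-pyran-5-yl]-4-methyl-4-[(triethylsilyl)oxy]pent-2-yn-1-ol (both carbinol epimers), via lithium acetylide 17 (not isolated)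
Conditions: 16 (1.3 equiv), n-BuLi (1.25 equiv), THF, −78 °C; then 14, −78 → −40 °C; aq. NaHCO3
Reagents that add atoms: none
Why: Deprotonation of the terminal alkyne and 1,2-addition of the lithium acetylide to the aldehyde of the vinylogous formate (acetylide addition to an aldehyde) builds the C5 side chain; the carbinol centre forms without control and is removed in step 11.

Step 11
Reactants: 18 1-[(2R,4S)-4-[(2R)-1-{[tert-butyl(diphenyl)silyl]oxy}-3-methylidene-6-(2-methyl-1,3-dioxolan-2-yl)hexan-2-yl]-2-ethoxy-3,4-dihydro-2H-pyran-5-yl]-4-methyl-4-[(triethylsilyl)oxy]pent-2-yn-1-ol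
Product: 19 1-[(2R,4S)-4-[(2R)-1-{[tert-butyl(diphenyl)silyl]oxy}-3-methylidene-6-(2-methyl-1,3-dioxolan-2-yl)hexan-2-yl]-2-ethoxy-3,4-dihydro-2H-pyran-5-yl]-4-methyl-4-[(triethylsilyl)oxy]pent-2-yn-1-one
Conditions: activated MnO2 (20 equiv), CH2Cl2, rt (crude 18 used at once)
Reagents that add atoms: none
Why: MnO2 oxidation of a secondary alcohol that is both allylic and propargylic proceeds under neutral, anhydrous conditions that spare the acid-labile enol-ether carbinol, the acetal and the ketal.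

Step 12
Reactants: 19 1-[(2R,4S)-4-[(2R)-1-{[tert-butyl(diphenyl)silyl]oxy}-3-methylidene-6-(2-methyl-1,3-dioxolan-2-yl)hexan-2-yl]-2-ethoxy-3,4-dihydro-2H-pyran-5-yl]-4-methyl-4-[(triethylsilyl)oxy]pent-2-yn-1-one
Product: 20 (2Z)-1-[(2R,4S)-4-[(2R)-1-{[tert-butyl(diphenyl)silyl]oxy}-3-methylidene-6-(2-methyl-1,3-dioxolan-2-yl)hexan-2-yl]-2-ethoxy-3,4-dihydro-2H-pyran-5-yl]-4-methyl-4-[(triethylsilyl)oxy]pent-2-en-1-one
Conditions: H2 (1 atm), Pd/CaCO3 poisoned with Pb(OAc)2 (Lindlar catalyst), quinoline, EtOAc, rt, stopped at one equivalent of H2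
Reagents that add atoms: none
Why: Lindlar semi-hydrogenation delivers H2 syn to the alkyne on poisoned palladium and stops at the Z-enone, the geometry that later lets the tertiary oxygen reach the ketone carbon; the hindered alkene and the push–pull enol ether are not reduced.

Step 13
Reactants: 20 (2Z)-1-[(2R,4S)-4-[(2R)-1-{[tert-butyl(diphenyl)silyl]oxy}-3-methylidene-6-(2-methyl-1,3-dioxolan-2-yl)hexan-2-yl]-2-ethoxy-3,4-dihydro-2H-pyran-5-yl]-4-methyl-4-[(triethylsilyl)oxy]pent-2-en-1-one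
Product: 21 (2Z)-1-[(2R,4S)-2-ethoxy-4-[(2R)-1-hydroxy-3-methylidene-6-(2-methyl-1,3-dioxolan-2-yl)hexan-2-yl]-3,4-dihydro-2H-pyran-5-yl]-4-hydroxy-4-methylpent-2-en-1-one
Conditions: Bu4NF (4 equiv), AcOH (4 equiv), THF, rt → 35 °C
Reagents that add atoms: none
Why: Fluoride-induced cleavage of both silyl ethers (desilylation); acetic acid buffering keeps the freed primary alcohol from adding to C6 of the vinylogous ester and the medium from isomerising the Z-enone (21 may sit partly as its cyclic hemiketal, which converges in step 15).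

Step 14
Reactants: 21 (2Z)-1-[(2R,4S)-2-ethoxy-4-[(2R)-1-hydroxy-3-methylidene-6-(2-methyl-1,3-dioxolan-2-yl)hexan-2-yl]-3,4-dihydro-2H-pyran-5-yl]-4-hydroxy-4-methylpent-2-en-1-one
Product: 23 (2R)-2-[(2R,4S)-2-ethoxy-5-[(2Z)-4-hydroxy-4-methylpent-2-enoyl]-3,4-dihydro-2H-pyran-4-yl]-3-methylidene-6-(2-methyl-1,3-dioxolan-2-yl)hexanoic acid, via aldehyde 22 (not isolated)
Conditions: TEMPO (0.2 equiv), PhI(OAc)2 (2.5 equiv), MeCN/pH 7 phosphate buffer (1:1), 0 °C → rt
Reagents that add atoms: water, O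
Why: TEMPO-catalysed oxidation with PhI(OAc)2 in aqueous medium takes the primary alcohol through aldehyde 22 and its hydrate to the acid at near-neutral pH, fast enough that the allylic Cα centre should not epimerise; the tertiary alcohol cannot be oxidised and both aldehyde equivalents are still masked in the pyran.

Step 15
Reactants: 23 (2R)-2-[(2R,4S)-2-ethoxy-5-[(2Z)-4-hydroxy-4-methylpent-2-enoyl]-3,4-dihydro-2H-pyran-4-yl]-3-methylidene-6-(2-methyl-1,3-dioxolan-2-yl)hexanoic acid
Product: 25 CNP0150297.1 (2R,3S)-3-[(1E)-1-(5,5-dimethylfuran-2(5H)-ylidene)-2-oxoethyl]-5-oxo-2-(6-oxohept-1-en-2-yl)pentanoic acid, via ring-opened tricarbonyl 24 (not isolated)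
Conditions: 1 M aq. HCl/THF (1:3), 0 °C → rt
Reagents that add atoms: water, O
Why: Aqueous acid hydrolyses the 2-ethoxy acetal (opening the pyran to the CH2CHO arm and the β-keto aldehyde 24) and the dioxolane, after which the tertiary alcohol adds 5-exo-trig to the ketone carbon and water is lost (acetal hydrolysis followed by vinylogous transesterification), the push–pull enol ether equilibrating to the E isomer; acid and not base is used so that Cα and Cβ are not exposed to enolate or retro-Michael pathways.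

## Compound list

1 | hex-5-ynoic acid | C#CCCCC(=O)O | starting material
2 | hept-6-yn-2-one | C#CCCCC(C)=O | intermediate
3 | 2-methyl-2-(pent-4-yn-1-yl)-1,3-dioxolane | C#CCCCC1(C)OCCO1 | intermediate
4 | (Z)-but-2-ene-1,4-diol | OC/C=C\CO | starting material
5 | (Z)-4-{[tert-butyl(diphenyl)silyl]oxy}but-2-en-1-ol | OC/C=C\CO[Si](c1ccccc1)(c1ccccc1)C(C)(C)C | intermediate
6 | (Z)-4-{[tert-butyl(diphenyl)silyl]oxy}but-2-en-1-yl diethyl phosphate | CCOP(=O)(OCC)OC/C=C\CO[Si](c1ccccc1)(c1ccccc1)C(C)(C)C | intermediate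
7 | bis(2-methylpropyl)[5-(2-methyl-1,3-dioxolan-2-yl)pent-1-en-2-yl]aluminium | C=C(CCCC1(C)OCCO1)[Al](CC(C)C)CC(C)C | intermediate
8 | tert-butyl{[(2R)-2-ethenyl-3-methylidene-6-(2-methyl-1,3-dioxolan-2-yl)hexyl]oxy}diphenylsilane | C=C(CCCC1(C)OCCO1)[C@H](CO[Si](c2ccccc2)(c2ccccc2)C(C)(C)C)C=C | intermediate
9 | (E)-but-2-enal (crotonaldehyde) | C/C=C/C=O | starting material
10 | (2E,4R)-4-({[tert-butyl(diphenyl)silyl]oxy}methyl)-5-methylidene-8-(2-methyl-1,3-dioxolan-2-yl)oct-2-enal | C=C(CCCC1(C)OCCO1)[C@H](CO[Si](c2ccccc2)(c2ccccc2)C(C)(C)C)/C=C/C=O | intermediate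
11 | ethyl vinyl ether | C=COCC | starting material
12 | tert-butyl{[(2R)-2-[(2R,4S)-2-ethoxy-3,4-dihydro-2H-pyran-4-yl]-3-methylidene-6-(2-methyl-1,3-dioxolan-2-yl)hexyl]oxy}diphenylsilane | C=C(CCCC1(C)OCCO1)[C@H](CO[Si](c3ccccc3)(c3ccccc3)C(C)(C)C)[C@@H]2C[C@H](OCC)OC=C2 | intermediate
13 | N-{[(2R,4S)-4-[(2R)-1-{[tert-butyl(diphenyl)silyl]oxy}-3-methylidene-6-(2-methyl-1,3-dioxolan-2-yl)hexan-2-yl]-2-ethoxy-3,4-dihydro-2H-pyran-5-yl]methylidene}-N-methylmethanaminium chloride | C=C(CCCC1(C)OCCO1)[C@H](CO[Si](c3ccccc3)(c3ccccc3)C(C)(C)C)[C@@H]2C[C@H](OCC)OC=C2C=[N+](C)C.[Cl-] | intermediate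
14 | (2R,4S)-4-[(2R)-1-{[tert-butyl(diphenyl)silyl]oxy}-3-methylidene-6-(2-methyl-1,3-dioxolan-2-yl)hexan-2-yl]-2-ethoxy-3,4-dihydro-2H-pyran-5-carbaldehyde | C=C(CCCC1(C)OCCO1)[C@H](CO[Si](c3ccccc3)(c3ccccc3)C(C)(C)C)[C@@H]2C[C@H](OCC)OC=C2C=O | intermediate
15 | 2-methylbut-3-yn-2-ol | C#CC(C)(C)O | starting material
16 | triethyl[(2-methylbut-3-yn-2-yl)oxy]silane | C#CC(C)(C)O[Si](CC)(CC)CC | intermediate
17 | lithium 3-methyl-3-[(triethylsilyl)oxy]but-1-yn-1-ide | [Li]C#CC(C)(C)O[Si](CC)(CC)CC | intermediate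
18 | 1-[(2R,4S)-4-[(2R)-1-{[tert-butyl(diphenyl)silyl]oxy}-3-methylidene-6-(2-methyl-1,3-dioxolan-2-yl)hexan-2-yl]-2-ethoxy-3,4-dihydro-2H-pyran-5-yl]-4-methyl-4-[(triethylsilyl)oxy]pent-2-yn-1-ol (both carbinol epimers) | C=C(CCCC1(C)OCCO1)[C@H](CO[Si](c3ccccc3)(c3ccccc3)C(C)(C)C)[C@@H]2C[C@H](OCC)OC=C2C(O)C#CC(C)(C)O[Si](CC)(CC)CC | intermediate
19 | 1-[(2R,4S)-4-[(2R)-1-{[tert-butyl(diphenyl)silyl]oxy}-3-methylidene-6-(2-methyl-1,3-dioxolan-2-yl)hexan-2-yl]-2-ethoxy-3,4-dihydro-2H-pyran-5-yl]-4-methyl-4-[(triethylsilyl)oxy]pent-2-yn-1-one | C=C(CCCC1(C)OCCO1)[C@H](CO[Si](c3ccccc3)(c3ccccc3)C(C)(C)C)[C@@H]2C[C@H](OCC)OC=C2C(=O)C#CC(C)(C)O[Si](CC)(CC)CC | intermediate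
20 | (2Z)-1-[(2R,4S)-4-[(2R)-1-{[tert-butyl(diphenyl)silyl]oxy}-3-methylidene-6-(2-methyl-1,3-dioxolan-2-yl)hexan-2-yl]-2-ethoxy-3,4-dihydro-2H-pyran-5-yl]-4-methyl-4-[(triethylsilyl)oxy]pent-2-en-1-one | C=C(CCCC1(C)OCCO1)[C@H](CO[Si](c3ccccc3)(c3ccccc3)C(C)(C)C)[C@@H]2C[C@H](OCC)OC=C2C(=O)/C=C\C(C)(C)O[Si](CC)(CC)CC | intermediate
21 | (2Z)-1-[(2R,4S)-2-ethoxy-4-[(2R)-1-hydroxy-3-methylidene-6-(2-methyl-1,3-dioxolan-2-yl)hexan-2-yl]-3,4-dihydro-2H-pyran-5-yl]-4-hydroxy-4-methylpent-2-en-1-one | C=C(CCCC1(C)OCCO1)[C@H](CO)[C@@H]2C[C@H](OCC)OC=C2C(=O)/C=C\C(C)(C)O | intermediate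
22 | (2R)-2-[(2R,4S)-2-ethoxy-5-[(2Z)-4-hydroxy-4-methylpent-2-enoyl]-3,4-dihydro-2H-pyran-4-yl]-3-methylidene-6-(2-methyl-1,3-dioxolan-2-yl)hexanal | C=C(CCCC1(C)OCCO1)[C@H](C=O)[C@@H]2C[C@H](OCC)OC=C2C(=O)/C=C\C(C)(C)O | intermediate
23 | (2R)-2-[(2R,4S)-2-ethoxy-5-[(2Z)-4-hydroxy-4-methylpent-2-enoyl]-3,4-dihydro-2H-pyran-4-yl]-3-methylidene-6-(2-methyl-1,3-dioxolan-2-yl)hexanoic acid | C=C(CCCC1(C)OCCO1)[C@H](C(=O)O)[C@@H]2C[C@H](OCC)OC=C2C(=O)/C=C\C(C)(C)O | intermediate
24 | (2R,3R)-3-[(4Z)-6-hydroxy-6-methyl-1,3-dioxohept-4-en-2-yl]-5-oxo-2-(6-oxohept-1-en-2-yl)pentanoic acid (keto and enol tautomers; same spatial arrangement at C3 as in 25, the descriptor differs by CIP priority only) | C=C(CCCC(C)=O)[C@H](C(=O)O)[C@H](CC=O)C(C=O)C(=O)/C=C\C(C)(C)O | intermediate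
25 | CNP0150297.1, (2R,3S)-3-[(1E)-1-(5,5-dimethylfuran-2(5H)-ylidene)-2-oxoethyl]-5-oxo-2-(6-oxohept-1-en-2-yl)pentanoic acid | C=C(CCCC(C)=O)[C@H](C(=O)O)[C@H](CC=O)/C(C=O)=C1/C=CC(C)(C)O1 | target

## Step count and risks

Total step count: 15. Longest linear sequence: 12 steps (1 → 2 → 3 → 8 → 10 → 12 → 14 → 18 → 19 → 20 → 21 → 23 → 25).

**Step 7 (key cycloaddition).** The cycloaddition may be too slow at the β-branched enal, or the catalyst may fail to override the facial bias of the Cα centre, so that the C4 epimer forms. The fallback sets out from 10 and comes back at 12; it tells the two arms of the latent dialdehyde apart by oxidation level instead of by cycloaddition. Iminium-catalysed Mukaiyama–Michael addition of tert-butyl(dimethyl){[1-(propan-2-ylsulfanyl)ethenyl]oxy}silane to 10 (5-benzyl-2-tert-butyl-3-methylimidazolidin-4-one salt, antipode chosen for attack on the Re face of C3) should give the thioester aldehyde F1. Silver-assisted hydrolysis of the thioester (AgNO3, 2,6-lutidine, aqueous THF) should give the oxo acid F2, and EtOH/PPTS should close it to the 6-ethoxy lactone F3. KN(SiMe3)2 and (PhO)2P(O)Cl should give the ketene acetal phosphate F4, and palladium-catalysed hydride reduction (Pd(PPh3)4, Bu3SnH) should give 12 together with its C2 epimer; both serve, because C2 becomes an aldehyde carbon in step 15.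

**Step 8 (formylation).** The HCl released during the iminium substitution may ionise the 2-ethoxy acetal or cleave the dioxolane before the hindered C5 is attacked. The fallback sets out from 12 and comes back at 14; it functionalises C5 through a vinyl anion instead of by electrophilic substitution. Br2 (1.0 equiv, CH2Cl2, −78 °C; the enol ether should react far faster than the 1,1-disubstituted alkene) adds across C5=C6 to give the dibromide F5, which is not isolated. DBU removes HBr to give the 5-bromo enol ether F6. Bromine–lithium exchange (t-BuLi, 2 equiv, THF, −78 °C) and a DMF quench should give 14.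

**Step 5 (allylic substitution).** The Z-configured, oxygen-bearing phosphate may give insufficient enantioselectivity or γ-selectivity. The fallback sets out from 5 and from 7 (made from 3 as in step 5) and comes back at 10; it sets Cα by 1,3-chirality transfer from a carbinol centre. Parikh–Doering oxidation of 5 with base-induced Z-to-E isomerisation should give the enal F7. Enantioselective methyl addition (Me2Zn, Ti(OiPr)4, chiral bis-sulfonamide ligand, antipode giving R) should give the allylic alcohol F8, and phosphorylation the secondary phosphate F9. Anti-SN2′ substitution of F9 with 7 under an achiral copper catalyst, (IMes)CuCl, should give the (R)-diene F10, which carries an E-propenyl group in place of vinyl. Cross-metathesis of F10 with 9 under the conditions of step 6 should give 10.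

## Further compounds

F1 | step 7 | S-propan-2-yl (3R)-3-[(2R)-1-{[tert-butyl(diphenyl)silyl]oxy}-3-methylidene-6-(2-methyl-1,3-dioxolan-2-yl)hexan-2-yl]-5-oxopentanethioate | C=C(CCCC1(C)OCCO1)[C@H](CO[Si](c2ccccc2)(c2ccccc2)C(C)(C)C)[C@@H](CC(=O)SC(C)C)CC=O
F2 | step 7 | (3R)-3-[(2R)-1-{[tert-butyl(diphenyl)silyl]oxy}-3-methylidene-6-(2-methyl-1,3-dioxolan-2-yl)hexan-2-yl]-5-oxopentanoic acid | C=C(CCCC1(C)OCCO1)[C@H](CO[Si](c2ccccc2)(c2ccccc2)C(C)(C)C)[C@@H](CC(=O)O)CC=O
F3 | step 7 | (4R)-4-[(2R)-1-{[tert-butyl(diphenyl)silyl]oxy}-3-methylidene-6-(2-methyl-1,3-dioxolan-2-yl)hexan-2-yl]-6-ethoxyoxan-2-one (both C6 epimers) | C=C(CCCC1(C)OCCO1)[C@H](CO[Si](c2ccccc2)(c2ccccc2)C(C)(C)C)[C@@H]3CC(OCC)OC(=O)C3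
F4 | step 7 | (4S)-4-[(2R)-1-{[tert-butyl(diphenyl)silyl]oxy}-3-methylidene-6-(2-methyl-1,3-dioxolan-2-yl)hexan-2-yl]-2-ethoxy-3,4-dihydro-2H-pyran-6-yl diphenyl phosphate (both C2 epimers) | C=C(CCCC1(C)OCCO1)[C@H](CO[Si](c2ccccc2)(c2ccccc2)C(C)(C)C)[C@@H]3CC(OCC)OC(OP(=O)(Oc4ccccc4)Oc4ccccc4)=C3
F5 | step 8 | tert-butyl{[(2R)-2-[(2R,4S)-5,6-dibromo-2-ethoxyoxan-4-yl]-3-methylidene-6-(2-methyl-1,3-dioxolan-2-yl)hexyl]oxy}diphenylsilane (mixture at C5 and C6) | C=C(CCCC1(C)OCCO1)[C@H](CO[Si](c3ccccc3)(c3ccccc3)C(C)(C)C)[C@@H]2C[C@H](OCC)OC(Br)C2Br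
F6 | step 8 | tert-butyl{[(2R)-2-[(2R,4S)-5-bromo-2-ethoxy-3,4-dihydro-2H-pyran-4-yl]-3-methylidene-6-(2-methyl-1,3-dioxolan-2-yl)hexyl]oxy}diphenylsilane | C=C(CCCC1(C)OCCO1)[C@H](CO[Si](c3ccccc3)(c3ccccc3)C(C)(C)C)[C@@H]2C[C@H](OCC)OC=C2Br
F7 | step 5 | (E)-4-{[tert-butyl(diphenyl)silyl]oxy}but-2-enal | O=C/C=C/CO[Si](c1ccccc1)(c1ccccc1)C(C)(C)C
F8 | step 5 | (2R,3E)-5-{[tert-butyl(diphenyl)silyl]oxy}pent-3-en-2-ol | C[C@@H](O)/C=C/CO[Si](c1ccccc1)(c1ccccc1)C(C)(C)C
F9 | step 5 | (2R,3E)-5-{[tert-butyl(diphenyl)silyl]oxy}pent-3-en-2-yl diethyl phosphate | C[C@@H](OP(=O)(OCC)OCC)/C=C/CO[Si](c1ccccc1)(c1ccccc1)C(C)(C)C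
F10 | step 5 | tert-butyl{[(2R,3E)-2-[5-(2-methyl-1,3-dioxolan-2-yl)pent-1-en-2-yl]pent-3-en-1-yl]oxy}diphenylsilane | C=C(CCCC1(C)OCCO1)[C@H](CO[Si](c2ccccc2)(c2ccccc2)C(C)(C)C)/C=C/C
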